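**Retrosynthetic overview**
1. Target ⇒ cut the C3–O(ester) bond: silyl ketene acetal of (S)-5-benzyl-γ-butyrolactone (C3 nucleophile) + bis(3,4-dimethoxybenzoyl) peroxide (electrophilic aroyloxy donor). This one C–O bond formation brings in the whole ester and sets C3 trans to the benzyl group.
2. (S)-5-Benzyl-γ-butyrolactone ⇒ (R)-2-benzyloxirane + the acetate enolate of tert-butyl acetate; the C5 configuration is bought with the epoxide.
3. Peroxide ⇒ 3,4-dimethoxybenzoyl chloride + hydrogen peroxide.
4. Ring order: the γ-lactone is the only ring made and is closed in step 1, before the C3–O bond; both benzene rings are bought.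

Assumption: (R)-2-benzyloxirane is bought as a catalogue epoxide; the target is read as (3R,5R), with the acyloxy and benzyl groups trans on the lactone.

**Route**

Step 1
Reactants: 1 (R)-2-benzyloxirane; 2 tert-butyl acetate
Product: 6 (S)-5-benzyldihydrofuran-2(3H)-one, via ester lithium enolate 3 (not isolated), via aluminium enolate 4 (not isolated), via hydroxy ester 5 (not isolated)
Conditions: LiN(i-Pr)2, THF, −78 °C; Et2AlCl; then 1, −78 → 0 °C; 1 M HCl; then TsOH (cat.), toluene, 80 °C
Reagents that add atoms: none
Why: Aluminium ester enolate opening of a terminal epoxide (SN2 at the unsubstituted carbon, stereocentre untouched) followed by acid-catalysed lactonisation of the γ-hydroxy tert-butyl ester, so C5 keeps the epoxide configuration and its descriptor changes from R to S only because the priority order changes.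

Step 2
Reactants: 7 3,4-dimethoxybenzoyl chloride
Product: 8 bis(3,4-dimethoxybenzoyl) peroxide
Conditions: 7 (2 equiv), 30% aq. H2O2 (1 equiv), NaOH (2 equiv), H2O/CH2Cl2, 0 °C; solid kept cold and used promptly
Reagents that add atoms: hydrogen peroxide, OO
Why: Schotten–Baumann double acylation of hydrogen peroxide, in which the hydroperoxide and then the peroxycarboxylate anion are alpha-effect nucleophiles that outcompete hydroxide for the acid chloride, while the neutral diaroyl peroxide moves into the organic phase away from the base.

Step 3
Reactants: 6 (S)-5-benzyldihydrofuran-2(3H)-one; 8 bis(3,4-dimethoxybenzoyl) peroxide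
Product: 11 (3R,5R)-5-benzyl-2-oxotetrahydrofuran-3-yl 3,4-dimethoxybenzoate, via lactone lithium enolate 9 (not isolated), via silyl ketene acetal 10 (not isolated)
Conditions: Me3SiCl, LiN(SiMe3)2, THF, −78 °C (in situ trapping); then 8 (1.2 equiv) in CH2Cl2, −78 → 0 °C; aq. NaHCO3
Reagents that add atoms: none
Why: Proposed new method: electrophilic aroyloxylation of a lactone silyl ketene acetal (a Rubottom-type oxidation with a diaroyl peroxide in place of the peracid), in which the electron-rich C3 of 10 attacks the O–O sigma-star orbital of 8 in an SN2 step at oxygen from the face opposite the C5 benzyl group, setting C3 as R and trans to benzyl (the C5 descriptor reads R in 11 only through the priority change), after which the expelled 3,4-dimethoxybenzoate removes the silyl group from the oxocarbenium ion; the neutral nucleophile avoids carbonyl attack on 8 and cannot deprotonate or epimerise the more acidic product, and the closest known reaction types are the alpha-benzoyloxylation of enamines and of stabilised enolates with dibenzoyl peroxide and the Rubottom oxidation of silyl enol ethers.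

**Compound list**
1 | (R)-2-benzyloxirane | C1[C@@H](Cc2ccccc2)O1 | starting material
2 | tert-butyl acetate | CC(=O)OC(C)(C)C | starting material
3 | lithium 1-(tert-butoxy)ethen-1-olate (lithium enolate of 2) | [Li+].[O-]C(=C)OC(C)(C)C | intermediate
4 | [(1-tert-butoxyethenyl)oxy]diethylalumane (diethylaluminium enolate of 2) | CC[Al](CC)OC(=C)OC(C)(C)C | intermediate
5 | tert-butyl (S)-4-hydroxy-5-phenylpentanoate | CC(C)(C)OC(=O)CC[C@@H](Cc1ccccc1)O | intermediate
6 | (S)-5-benzyldihydrofuran-2(3H)-one | O=C1CC[C@@H](Cc2ccccc2)O1 | intermediate
7 | 3,4-dimethoxybenzoyl chloride | COc1ccc(cc1OC)C(=O)Cl | starting material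
8 | bis(3,4-dimethoxybenzoyl) peroxide | COc1ccc(cc1OC)C(=O)OOC(=O)c1ccc(OC)c(OC)c1 | intermediate
9 | lithium (S)-5-benzyl-4,5-dihydrofuran-2-olate (lithium enolate of 6) | [Li+].[O-]C1=CC[C@@H](Cc2ccccc2)O1 | intermediate
10 | (S)-[(5-benzyl-4,5-dihydrofuran-2-yl)oxy]trimethylsilane | C[Si](C)(C)OC1=CC[C@@H](Cc2ccccc2)O1 | intermediate
11 | (3R,5R)-5-benzyl-2-oxotetrahydrofuran-3-yl 3,4-dimethoxybenzoate (trichoderolide F) | COc1ccc(C(=O)O[C@@H]2C[C@@H](Cc3ccccc3)OC2=O)cc1OC | target

**Count and risks**
Total step count: 3. Longest linear sequence: 2 steps (1 → 6 → 11); step 2 is a one-step side branch that makes the aroyloxy donor.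

Risk 1, step 3 (the new aroyloxylation). The O–O attack may be slow with the electron-rich peroxide, or the trans:cis ratio may be modest. The fallback uses known chemistry, sets out from 6 and comes back at 11. Compound 6 is treated with KN(SiMe3)2 in THF at −78 °C and then with 3-phenyl-2-(phenylsulfonyl)oxaziridine (enolate hydroxylation, oxygen delivered anti to the benzyl group). This gives (3R,5R)-5-benzyl-3-hydroxydihydrofuran-2(3H)-one F1. F1 is then esterified with 7 (pyridine, DMAP cat., CH2Cl2, 0 °C; NaHCO3 wash) to give 11.

Risk 2, step 1 (epoxide opening). The basic enolate may isomerise the benzylic epoxide to the allylic alcohol, or the opening may be incomplete. The fallback sets out from 1 and comes back at 6, and replaces the aluminium ester enolate by a non-basic stabilised malonate nucleophile followed by decarboxylation. Compound 1 is heated with diethyl malonate and NaOEt in EtOH; opening at the terminal carbon and lactonisation in the same pot give ethyl (5S)-5-benzyl-2-oxotetrahydrofuran-3-carboxylate F2 (both C3 epimers). Saponification with LiOH in THF/H2O and acidification give (5S)-5-benzyl-2-oxotetrahydrofuran-3-carboxylic acid F3. Heating F3 in xylene at 140 °C removes carbon dioxide and gives 6.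

Risk 3, step 2 (peroxide formation). Hydrolysis of the acid chloride or base-induced decomposition of the electron-rich peroxide may lower the yield. The fallback sets out from 7 and comes back at 8, and builds the peroxide in two separate acylations through an isolated peracid. Compound 7 is added to an excess of alkaline H2O2 (NaOH, THF/H2O, 0 °C) and the mixture is acidified to give 3,4-dimethoxyperoxybenzoic acid F4, which is isolated and titrated. F4 is then acylated with a second equivalent of 7 under biphasic NaHCO3/CH2Cl2 at 0 °C to give 8.

**Further compounds**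
F1 | step 3 | (3R,5R)-5-benzyl-3-hydroxydihydrofuran-2(3H)-one | O[C@@H]1C[C@@H](Cc2ccccc2)OC1=O
F2 | step 1 | ethyl (5S)-5-benzyl-2-oxotetrahydrofuran-3-carboxylate (both C3 epimers) | CCOC(=O)C1C[C@@H](Cc2ccccc2)OC1=O
F3 | step 1 | (5S)-5-benzyl-2-oxotetrahydrofuran-3-carboxylic acid (both C3 epimers) | OC(=O)C1C[C@@H](Cc2ccccc2)OC1=O
F4 | step 2 | 3,4-dimethoxyperoxybenzoic acid | COc1ccc(cc1OC)C(=O)OO
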